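**Strategy.** The α-ketol of ring C (C3–OH beside the C4 ketone, in the ring O1–C2–C3–C4–C4a–C8a) is the handle. A retro-acyloin shift of C2 from C3 back to C4 contracts ring C to a 2-phenyl-2,3-dihydrobenzofuran that carries OH and CHO on its C3. Forward, one α-ketol rearrangement of this hydroxy aldehyde expands the five-membered ring to the chromanone, creates the C4 ketone and sets C3 under control of C2. The precursor comes from a Sharpless epoxidation of a (Z)-2-aryl-3-phenylallyl alcohol whose ortho phenol opens the epoxide; the arene is assembled from 3,5-dimethoxyphenol by C-prenylation, benzofurandione formation and Wittig olefination.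

Key step: step 7

Remark: compounds 6 to 12 carry benzofuran numbering, 13 and 14 flavanone numbering; C2 keeps its number through the key step and benzofuran C3 becomes flavanone C4.

Step 1
Reactants: 1 3,5-dimethoxyphenol; 2 1-bromo-3-methylbut-2-ene (prenyl bromide)
Product: 3 3,5-dimethoxy-2-(3-methylbut-2-en-1-yl)phenol
Conditions: NaH, toluene, 0 °C to rt
Reagents that add atoms: none
Why: Ortho-C-alkylation of the sodium phenoxide as a tight ion pair in toluene (phenoxide C-allylation) should place the prenyl group on one of the two equivalent carbons flanked by OH and OMe and leave the other free for step 2; no stereocenter is formed.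

Step 2
Reactants: 3 3,5-dimethoxy-2-(3-methylbut-2-en-1-yl)phenol; 4 oxalyl chloride
Product: 6 4,6-dimethoxy-7-(3-methylbut-2-en-1-yl)-1-benzofuran-2,3-dione, via aryl chlorooxoacetate 5 (not isolated)
Conditions: 2,6-lutidine, CH2Cl2, −20 °C, then 40 °C
Reagents that add atoms: none
Why: O-Acylation of the phenol followed by intramolecular Friedel–Crafts acylation at the only free ortho carbon, which is activated by both methoxy groups, should close the keto lactone, while 2,6-lutidine takes up HCl so that the prenyl group never meets strong acid.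

Step 3
Reactants: 6 4,6-dimethoxy-7-(3-methylbut-2-en-1-yl)-1-benzofuran-2,3-dione; 7 benzyltriphenylphosphonium chloride
Product: 8 (3Z)-3-benzylidene-4,6-dimethoxy-7-(3-methylbut-2-en-1-yl)-1-benzofuran-2(3H)-one
Conditions: KOtBu, THF, 0 °C (ylide), then 6, −78 °C to rt
Reagents that add atoms: none
Why: Wittig olefination with the semi-stabilised ylide should occur at the ketone carbonyl C3, which is far more electrophilic than the lactone carbonyl, and should give mainly the Z alkene (phenyl syn to the lactone carbonyl) because the C4 methoxy group crowds the other side.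

Step 4
Reactants: 8 (3Z)-3-benzylidene-4,6-dimethoxy-7-(3-methylbut-2-en-1-yl)-1-benzofuran-2(3H)-one
Product: 9 (2Z)-2-[2-hydroxy-4,6-dimethoxy-3-(3-methylbut-2-en-1-yl)phenyl]-3-phenylprop-2-en-1-ol
Conditions: iBu2AlH, CH2Cl2, −78 to 0 °C; aq. potassium sodium tartrate
Reagents that add atoms: none
Why: 1,2-Hydride reduction of the unsaturated aryl lactone (lactone to diol reduction) should give the primary allylic alcohol and the free phenol with the alkene geometry unchanged.

Step 5
Reactants: 9 (2Z)-2-[2-hydroxy-4,6-dimethoxy-3-(3-methylbut-2-en-1-yl)phenyl]-3-phenylprop-2-en-1-ol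
Product: 11 (2R,3R)-3-(hydroxymethyl)-4,6-dimethoxy-7-(3-methylbut-2-en-1-yl)-2-phenyl-2,3-dihydro-1-benzofuran-3-ol, via epoxy alcohol 10 (not isolated)
Conditions: Ti(OiPr)4, D-(−)-diisopropyl tartrate, tBuOOH, 4 Å molecular sieves, CH2Cl2, −25 °C, then 0 °C
Reagents that add atoms: tert-butyl hydroperoxide, CC(C)(C)OO
Why: Sharpless asymmetric epoxidation with the D-(−)-tartrate should deliver oxygen to the alkene face that gives the (2R,3S) epoxide, and the titanium-bound epoxy alcohol is then opened at its benzylic C3 by the ortho phenol with inversion (titanium-assisted C3-selective epoxide opening), which fixes the 2R benzylic ether centre and leaves the tertiary carbinol in place.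

Step 6
Reactants: 11 (2R,3R)-3-(hydroxymethyl)-4,6-dimethoxy-7-(3-methylbut-2-en-1-yl)-2-phenyl-2,3-dihydro-1-benzofuran-3-ol
Product: 12 (2R,3S)-3-hydroxy-4,6-dimethoxy-7-(3-methylbut-2-en-1-yl)-2-phenyl-2,3-dihydro-1-benzofuran-3-carbaldehyde
Conditions: SO3·pyridine, DMSO, iPr2NEt, CH2Cl2, 0 °C
Reagents that add atoms: none
Why: Parikh–Doering oxidation converts only the primary alcohol, since the tertiary benzylic alcohol has no carbinol hydrogen, and its mild basic conditions should spare the prenyl group and both stereocenters.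

Step 7
Reactants: 12 (2R,3S)-3-hydroxy-4,6-dimethoxy-7-(3-methylbut-2-en-1-yl)-2-phenyl-2,3-dihydro-1-benzofuran-3-carbaldehyde
Product: 13 (2R,3R)-3-hydroxy-5,7-dimethoxy-8-(3-methylbut-2-en-1-yl)-2-phenyl-2,3-dihydro-4H-chromen-4-one
Conditions: MgBr2·OEt2, iPr2NEt, CH2Cl2, 0 °C to rt; aq. NH4Cl
Reagents that add atoms: none
Why: Deprotonation of the tertiary hydroxyl in the magnesium chelate that also binds the formyl oxygen gives an alkoxide whose push sends the ring bond C2–C3 of the dihydrobenzofuran (C2 bears O1 and phenyl) to the formyl carbon, so the old carbinol carbon becomes the C4 ketone and the formyl carbon becomes C3–OH; this is an α-ketol (acyloin) rearrangement, and the closest known cases are the ring enlargements of 1-hydroxycycloalkanecarbaldehydes and the D-homoannulation of 17-hydroxy-20-keto steroids. Ring C (O1, C2, C3, C4, C4a, C8a) is formed by one-carbon ring expansion of the five-membered ring (O1, C2, C3, C3a, C7a), not by a cyclisation, so no closure mode applies. C2 migrates with retention and keeps the R configuration set in step 5. The new centre C3 is set by the syn-periplanar five-membered chelate, in which C2 sits over the formyl face that leads to 3R (2,3-trans); the same isomer is the thermodynamically preferred one if C3 equilibrates through the enediolate. The step needs migration of C2 in preference to the aryl carbon C3a and rearrangement in preference to loss of water: the aryl group that stays behind stabilises the carbon turning into the carbonyl, its plane is locked in the ring plane and poorly placed for bridging, an alkoxide next to a formyl group does not ionise, and the product is a ketone conjugated with the dimethoxy arene, which makes the shift downhill.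

Step 8
Reactants: 13 (2R,3R)-3-hydroxy-5,7-dimethoxy-8-(3-methylbut-2-en-1-yl)-2-phenyl-2,3-dihydro-4H-chromen-4-one
Product: 14 (2R,3R)-3,5-dihydroxy-7-methoxy-8-(3-methylbut-2-en-1-yl)-2-phenyl-2,3-dihydro-4H-chromen-4-one
Conditions: MgI2, Et2O–toluene, 60 °C; aq. NH4Cl
Reagents that add atoms: none
Why: Magnesium chelated between the C4 carbonyl and the peri C5 methoxy oxygen activates only that methyl group for SN2 attack by iodide (chelation-controlled ether cleavage), so the C7 methoxy group, the prenyl group and the C2 and C3 centres should stay untouched.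

**Compound list**

1 | 3,5-dimethoxyphenol | COc1cc(O)cc(OC)c1 | starting material
2 | 1-bromo-3-methylbut-2-ene | CC(C)=CCBr | starting material
3 | 3,5-dimethoxy-2-(3-methylbut-2-en-1-yl)phenol | COc1cc(O)c(CC=C(C)C)c(OC)c1 | intermediate
4 | oxalyl chloride | O=C(Cl)C(=O)Cl | starting material
5 | 3,5-dimethoxy-2-(3-methylbut-2-en-1-yl)phenyl chlorooxoacetate | COc1cc(OC(=O)C(=O)Cl)c(CC=C(C)C)c(OC)c1 | intermediate
6 | 4,6-dimethoxy-7-(3-methylbut-2-en-1-yl)-1-benzofuran-2,3-dione | COc1cc(OC)c2c(c1CC=C(C)C)OC(=O)C2=O | intermediate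
7 | benzyltriphenylphosphonium chloride | [Cl-].c1ccc(cc1)C[P+](c1ccccc1)(c1ccccc1)c1ccccc1 | starting material
8 | (3Z)-3-benzylidene-4,6-dimethoxy-7-(3-methylbut-2-en-1-yl)-1-benzofuran-2(3H)-one | COc1cc(OC)c2c(c1CC=C(C)C)OC(=O)/C2=C\c1ccccc1 | intermediate
9 | (2Z)-2-[2-hydroxy-4,6-dimethoxy-3-(3-methylbut-2-en-1-yl)phenyl]-3-phenylprop-2-en-1-ol | OC/C(=C\c1ccccc1)c1c(O)c(CC=C(C)C)c(OC)cc1OC | intermediate
10 | [(2R,3S)-2-[2-hydroxy-4,6-dimethoxy-3-(3-methylbut-2-en-1-yl)phenyl]-3-phenyloxiran-2-yl]methanol | OC[C@]1(O[C@H]1c1ccccc1)c1c(O)c(CC=C(C)C)c(OC)cc1OC | intermediate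
11 | (2R,3R)-3-(hydroxymethyl)-4,6-dimethoxy-7-(3-methylbut-2-en-1-yl)-2-phenyl-2,3-dihydro-1-benzofuran-3-ol | COc1cc(OC)c2c(c1CC=C(C)C)O[C@H](c1ccccc1)[C@]2(O)CO | intermediate
12 | (2R,3S)-3-hydroxy-4,6-dimethoxy-7-(3-methylbut-2-en-1-yl)-2-phenyl-2,3-dihydro-1-benzofuran-3-carbaldehyde | COc1cc(OC)c2c(c1CC=C(C)C)O[C@H](c1ccccc1)[C@]2(O)C=O | intermediate
13 | (2R,3R)-3-hydroxy-5,7-dimethoxy-8-(3-methylbut-2-en-1-yl)-2-phenyl-2,3-dihydro-4H-chromen-4-one | COc1cc(OC)c2c(c1CC=C(C)C)O[C@H](c1ccccc1)[C@@H](O)C2=O | intermediate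
14 | (2R,3R)-3,5-dihydroxy-7-methoxy-8-(3-methylbut-2-en-1-yl)-2-phenyl-2,3-dihydro-4H-chromen-4-one | COc1cc(O)c2c(c1CC=C(C)C)O[C@H](c1ccccc1)[C@@H](O)C2=O | target

Total step count: 8
Longest linear sequence: 8 steps (from 1 to 14)

**Steps most likely to fail**

1. Step 7. The electron-rich aryl carbon may migrate in competition with C2, which leads into the isomeric 3-oxo series where C2 could epimerise. The tertiary benzylic alkoxide may also lose water and aromatise to the benzofuran, or the product may open by β-elimination of the aryloxide under the amine. Fallback, setting out from 11 and coming back at 13: selective mesylation of the primary hydroxyl (MsCl, 2,4,6-collidine, CH2Cl2, −20 °C) would give [(2R,3R)-3-hydroxy-4,6-dimethoxy-7-(3-methylbut-2-en-1-yl)-2-phenyl-2,3-dihydro-1-benzofuran-3-yl]methyl methanesulfonate F1. Et3Al (CH2Cl2, −78 °C) would form the aluminium alkoxide and drive a semipinacol shift of C2 onto the CH2 carbon, again a five-to-six ring expansion, to (2S)-5,7-dimethoxy-8-(3-methylbut-2-en-1-yl)-2-phenyl-2,3-dihydro-4H-chromen-4-one F2. Enolisation with in situ trapping (LiN(SiMe3)2, Me3SiCl, THF, −78 °C) would give the silyl enol ether trimethyl{[(2S)-5,7-dimethoxy-8-(3-methylbut-2-en-1-yl)-2-phenyl-2H-chromen-4-yl]oxy}silane F3. Rubottom oxidation with one equivalent of dimethyldioxirane at −78 °C, anti to the C2 phenyl group, followed by mild desilylation, should then install the 3-hydroxyl trans and return to 13.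

2. Step 5. Facial selectivity may be poor because the phenyl group is cis to the hydroxymethyl group. The free phenol may sequester titanium or direct oxidation of the prenyl alkene. The aryl-substituted epoxide carbon may ionise before the phenol attacks C3. Fallback, setting out from 8 and coming back at 12: the lactone keeps the phenol masked, and nucleophilic (Weitz–Scheffer) epoxidation of the benzylidene lactone with tBuOOH, solid K2CO3 and a cinchona-derived quaternary ammonium phase-transfer catalyst of the appropriate enantiomeric series (toluene, 0 °C) would give (3S,3'S)-4,6-dimethoxy-7-(3-methylbut-2-en-1-yl)-3'-phenyl-2H-spiro[1-benzofuran-3,2'-oxiran]-2-one F4. Methanolysis of the aryl lactone (K2CO3, MeOH, 0 °C) frees the phenoxide, which opens the epoxide at the benzylic carbon with inversion to methyl (2R,3S)-3-hydroxy-4,6-dimethoxy-7-(3-methylbut-2-en-1-yl)-2-phenyl-2,3-dihydro-1-benzofuran-3-carboxylate F5. Half-reduction of this α-hydroxy ester (iBu2AlH, CH2Cl2, −78 °C) should give 12 directly.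

3. Step 2. HCl may add to the prenyl alkene or cyclise the ortho-prenyl phenol to a chroman before O-acylation is complete, or the ring closure may not proceed without a Lewis acid. Fallback, setting out from 3 and coming back at 6: acid-free ortho-specific hydroxyalkylation of the bromomagnesium phenoxide (EtMgBr, then ethyl glyoxylate, toluene–Et2O, 0 °C to rt) would give racemic ethyl 2-hydroxy-2-[2-hydroxy-4,6-dimethoxy-3-(3-methylbut-2-en-1-yl)phenyl]acetate F6. Warming in toluene should lactonise it to racemic 3-hydroxy-4,6-dimethoxy-7-(3-methylbut-2-en-1-yl)-1-benzofuran-2(3H)-one F7. Oxidation of the benzylic carbinol with MnO2 (CH2Cl2, rt) would then give 6.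

**Further compounds**

F1 | step 7 | [(2R,3R)-3-hydroxy-4,6-dimethoxy-7-(3-methylbut-2-en-1-yl)-2-phenyl-2,3-dihydro-1-benzofuran-3-yl]methyl methanesulfonate | COc1cc(OC)c2c(c1CC=C(C)C)O[C@H](c1ccccc1)[C@]2(O)COS(C)(=O)=O
F2 | step 7 | (2S)-5,7-dimethoxy-8-(3-methylbut-2-en-1-yl)-2-phenyl-2,3-dihydro-4H-chromen-4-one | COc1cc(OC)c2c(c1CC=C(C)C)O[C@H](c1ccccc1)CC2=O
F3 | step 7 | trimethyl{[(2S)-5,7-dimethoxy-8-(3-methylbut-2-en-1-yl)-2-phenyl-2H-chromen-4-yl]oxy}silane | COc1cc(OC)c2c(c1CC=C(C)C)O[C@H](c1ccccc1)C=C2O[Si](C)(C)C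
F4 | step 5 | (3S,3'S)-4,6-dimethoxy-7-(3-methylbut-2-en-1-yl)-3'-phenyl-2H-spiro[1-benzofuran-3,2'-oxiran]-2-one | O=C1Oc2c(CC=C(C)C)c(OC)cc(OC)c2[C@@]13O[C@H]3c1ccccc1
F5 | step 5 | methyl (2R,3S)-3-hydroxy-4,6-dimethoxy-7-(3-methylbut-2-en-1-yl)-2-phenyl-2,3-dihydro-1-benzofuran-3-carboxylate | COc1cc(OC)c2c(c1CC=C(C)C)O[C@H](c1ccccc1)[C@]2(O)C(=O)OC
F6 | step 2 | ethyl 2-hydroxy-2-[2-hydroxy-4,6-dimethoxy-3-(3-methylbut-2-en-1-yl)phenyl]acetate (racemic) | CCOC(=O)C(O)c1c(O)c(CC=C(C)C)c(OC)cc1OC
F7 | step 2 | 3-hydroxy-4,6-dimethoxy-7-(3-methylbut-2-en-1-yl)-1-benzofuran-2(3H)-one (racemic) | COc1cc(OC)c2c(c1CC=C(C)C)OC(=O)C2O
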